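**Plan**

1. Numbering and feature: ring A is C1 (quaternary, bears C12H2OAc)–C2–C3(OH)–C4(OAc)–C5(CMe2)–C6; the cage arms are C6–C7–C8, C1–C9 and C6–C11(OAc)–C10(Me), with cyclopropane C8–C9–C10. O3 and C12 are syn-diaxial on ring A, so they can be tied as a γ-lactone whose exocyclic C1=C9 bond is a dienophile, and C6=C11–C10=C8 (C7 as CH2) is a cyclopentadiene latent in the cage.
2. Retrosynthesis: adjust the acetates and open the lactone; cut C9–C10 (cyclopropane, from the exo-epoxide of C10=C11); cut C1–C6 and C8–C9 together (intramolecular Diels–Alder); cut C2–C3 (Barbier allylation), C10–CH3, C6–C11 (aldol) and C6–C7 (Grignard).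
3. Forward: (R)-pantolactone supplies C3–C6; a cyclopentenone is built on C6, the α-methylene lactone on C3, then the methylcyclopentadiene; the [4+2] step closes ring A and the bicyclo[2.2.1]heptene; epoxide opening closes the cyclopropane.
4. Stereochemistry: C4 from (R)-pantolactone; C3 by Felkin–Anh addition; C1, C6 and C8 in the cycloaddition (lactone tether, carbonyl-exo); C11 by exo epoxidation; C9 and C10 by ring closure on the endo face with inversion at C10.
5. Endgame: lactone reduction, desilylation, then acetylation of C11/C12 under a transient C3/C4 boronate and a last selective acetylation of C4–OH.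

Key step: step 11

Remark: cyclopentadiene 17 is handled as the equilibrating mixture of its 1,5-hydrogen-shift isomers and is drawn as the tautomer that cyclises.

**Route**

Step 1
Reactants: 1 (R)-pantolactone
Product: 2 (3R)-4,4-dimethyl-3-(triisopropylsilyloxy)oxolan-2-one
Conditions: TIPSOTf, 2,6-lutidine, CH2Cl2, 0 to 23 °C
Reagents that add atoms: triisopropylsilyl trifluoromethanesulfonate, CC(C)[Si](OS(=O)(=O)C(F)(F)F)(C(C)C)C(C)C
Why: Silyl ether formation with the silyl triflate on the hindered secondary alcohol; the bulky TIPS group resists O-to-O migration under the basic steps and later enforces non-chelated addition at C3.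

Step 2
Reactants: 2 (3R)-4,4-dimethyl-3-(triisopropylsilyloxy)oxolan-2-one
Product: 3 (3R)-4,4-dimethyl-3-(triisopropylsilyloxy)oxolan-2-ol (lactol; both anomers)
Conditions: i-Bu2AlH, CH2Cl2, −78 °C; aq. potassium sodium tartrate
Reagents that add atoms: none
Why: Partial reduction of a lactone to the lactol with i-Bu2AlH, the tetrahedral aluminate persisting at −78 °C; the hemiacetal centre is lost in step 3.

Step 3
Reactants: 3 (3R)-4,4-dimethyl-3-(triisopropylsilyloxy)oxolan-2-ol
Product: 4 (3S)-2,2-dimethyl-3-(triisopropylsilyloxy)pent-4-en-1-ol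
Conditions: Ph3PCH3Br, n-BuLi, THF, 0 °C; then 3, −78 to 23 °C
Reagents that add atoms: methyltriphenylphosphonium bromide, C[P+](c1ccccc1)(c1ccccc1)c1ccccc1.[Br-]
Why: Wittig methylenation of the lactol through its open hydroxy-aldehyde form masks C3 as a vinyl group and frees the C6 hydroxyl; the lithium counter-ion and low temperature should keep C4 from epimerising.

Step 4
Reactants: 4 (3S)-2,2-dimethyl-3-(triisopropylsilyloxy)pent-4-en-1-ol
Product: 5 (3S)-2,2-dimethyl-3-(triisopropylsilyloxy)pent-4-enal
Conditions: Dess–Martin periodinane, NaHCO3, CH2Cl2, 23 °C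
Reagents that add atoms: none
Why: Dess–Martin oxidation of the neopentyl primary alcohol to a non-enolisable aldehyde (C6).

Step 5
Reactants: 5 (3S)-2,2-dimethyl-3-(triisopropylsilyloxy)pent-4-enal; 6 2-(2-bromoethyl)-2-methyl-1,3-dioxolane
Product: 7 (5S)-4,4-dimethyl-1-(2-methyl-1,3-dioxolan-2-yl)-5-(triisopropylsilyloxy)hept-6-en-3-ol (both carbinol epimers)
Conditions: 6, Mg, THF, 25 °C; then 5, −20 to 0 °C; aq. NH4Cl
Reagents that add atoms: none
Why: Grignard addition of the masked 3-oxobutyl reagent to the aldehyde forms C6–C7 and brings in C7, C8, C10 and C11; the carbinol configuration is removed in step 6.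

Step 6
Reactants: 7 (5S)-4,4-dimethyl-1-(2-methyl-1,3-dioxolan-2-yl)-5-(triisopropylsilyloxy)hept-6-en-3-ol
Product: 8 (5S)-4,4-dimethyl-1-(2-methyl-1,3-dioxolan-2-yl)-5-(triisopropylsilyloxy)hept-6-en-3-one
Conditions: Dess–Martin periodinane, NaHCO3, CH2Cl2, 23 °C
Reagents that add atoms: none
Why: Dess–Martin oxidation of the secondary alcohol to the C6 ketone.

Step 7
Reactants: 8 (5S)-4,4-dimethyl-1-(2-methyl-1,3-dioxolan-2-yl)-5-(triisopropylsilyloxy)hept-6-en-3-one
Product: 10 3-[(3S)-2-methyl-3-(triisopropylsilyloxy)pent-4-en-2-yl]cyclopent-2-en-1-one, via 1,4-diketone 9 (not isolated)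
Conditions: 1 M HCl, THF, 23 °C; then 2 M NaOH, MeOH, 65 °C
Reagents that add atoms: water, O
Why: Acid hydrolysis of the dioxolane unmasks the 1,4-diketone, and base-mediated intramolecular aldol condensation of the methyl-ketone enolate onto the C6 ketone (the only mode that gives a five-membered ring; C5 has no hydrogen, so no retro-aldol or elimination) forms C6=C11.

Step 8
Reactants: 10 3-[(3S)-2-methyl-3-(triisopropylsilyloxy)pent-4-en-2-yl]cyclopent-2-en-1-one
Product: 12 (2R)-3-methyl-3-(3-oxocyclopent-1-en-1-yl)-2-(triisopropylsilyloxy)butanal, via ozonide 11 (not isolated)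
Conditions: O3, CH2Cl2, −78 °C (Sudan red 7B end point); then PPh3, −78 to 23 °C
Reagents that add atoms: ozone, [O-][O+]=O
Why: Ozonolysis with reductive work-up cleaves the monosubstituted vinyl group much faster than the electron-poor trisubstituted enone alkene and unveils the C3 aldehyde under neutral conditions that leave C4 untouched.

Step 9
Reactants: 12 (2R)-3-methyl-3-(3-oxocyclopent-1-en-1-yl)-2-(triisopropylsilyloxy)butanal; 13 methyl 2-(bromomethyl)acrylate
Product: 15 (5S)-3-methylidene-5-[(1R)-2-methyl-2-(3-oxocyclopent-1-en-1-yl)-1-(triisopropylsilyloxy)propyl]oxolan-2-one, via hydroxy ester 14 (not isolated)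
Conditions: 13, Zn dust, THF/sat. aq. NH4Cl, 0 to 23 °C; then TsOH·H2O (cat.), CH2Cl2, 23 °C
Reagents that add atoms: none
Why: Zinc Barbier allylation (SE2′ attack of the 2-(methoxycarbonyl)allylzinc reagent on the aldehyde, which is far more reactive than the enone ketone) followed by acid-catalysed lactonisation; C3 is set by Felkin–Anh/Cornforth (non-chelated) addition anti to the C4 silyloxy group, giving the 3,4-anti relationship.

Step 10
Reactants: 15 (5S)-3-methylidene-5-[(1R)-2-methyl-2-(3-oxocyclopent-1-en-1-yl)-1-(triisopropylsilyloxy)propyl]oxolan-2-one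
Product: 17 (5S)-3-methylidene-5-[(1R)-2-methyl-2-(3-methylcyclopenta-1,3-dien-1-yl)-1-(triisopropylsilyloxy)propyl]oxolan-2-one, via tertiary allylic alcohol 16 (not isolated)
Conditions: MeLi, CeCl3, THF, −78 °C; aq. NH4Cl; then TsOH·H2O (2 mol %), CH2Cl2, 0 °C
Reagents that add atoms: methyllithium, [Li]C
Why: Organocerium 1,2-addition to the enone carbonyl (a ketone reacts well before the conjugated lactone at −78 °C) and acid-catalysed dehydration of the tertiary allylic alcohol through its allyl cation give the 1,3-disubstituted cyclopentadiene.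

Step 11
Reactants: 17 (5S)-3-methylidene-5-[(1R)-2-methyl-2-(3-methylcyclopenta-1,3-dien-1-yl)-1-(triisopropylsilyloxy)propyl]oxolan-2-one
Product: 18 lactone-bridged tricyclic norbornene (new bonds C1–C6 and C8–C9; C12 carbonyl exo on C1; C2 endo; C10(Me)=C11 alkene; C4–OTIPS)
Conditions: PhMe (0.01 M), BHT, 110 °C
Reagents that add atoms: none
Why: 1,5-Hydrogen shifts interconvert the cyclopentadiene tautomers, and the one with C6 and C8 as diene termini adds in a concerted suprafacial [4+2] fashion to the s-cis-locked α-methylene lactone; this is an intramolecular Diels–Alder reaction of a 1-substituted cyclopentadiene through a four-atom link, closest to the carbonyl-exo additions of cyclopentadiene to α-methylene-γ-butyrolactones. Ring A closes as a six-membered ring through a chair-like transition state by the C1–C6 bond (link C2–C3–C4–C5), and the bicyclo[2.2.1]heptene closes by the C8–C9 bond with C7 as the one-carbon bridge. C1 is controlled by C3, because the lactone holds O3 and C12 cis and C6 can reach C1 only on the alkene face that carries C4. C6 and C8 follow from the carbonyl-exo orientation (C12 toward C7, C2 under the C10=C11 bridge), which α-methylene lactones prefer and which places the C4 silyloxy group equatorial on the forming chair. The step needs this exo mode and the C6/C8-terminus tautomer: the tautomer with the methyl-bearing C10 as a terminus would have to form a second fully substituted bond, and the tautomer with C6 internal cannot reach the dienophile, so the mixture should drain through the drawn isomer.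

Step 12
Reactants: 18 lactone-bridged tricyclic norbornene
Product: 19 exo-10,11-epoxide of 18
Conditions: mCPBA, NaHCO3, CH2Cl2, 0 °C
Reagents that add atoms: 3-chloroperoxybenzoic acid, OOC(=O)c1cccc(Cl)c1
Why: Prilezhaev epoxidation of the trisubstituted norbornene from the exo face (syn to C7), the endo face being shielded by C2 and C9; this sets the C11–O bond on the C7 side.

Step 13
Reactants: 19 exo-10,11-epoxide of 18
Product: 20 nortricyclanol lactone (cyclopropane C8–C9–C10; C11–OH on the C7 side; C12/O3 lactone; C4–OTIPS)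
Conditions: B(C6F5)3 (5 mol %), CH2Cl2, −40 to 0 °C
Reagents that add atoms: none
Why: Proposed new method: Lewis-acid ionisation of the trisubstituted exo-epoxide at the tertiary C10–O bond, assisted by the antiperiplanar C8–C9 σ bond, gives a 2-methyl-2-norbornyl-type cation that loses the exo proton at C9 (W arrangement) with C9–C10 bond formation, inverting C10 and leaving C11–O exo; a 3,2-hydride shift to a C11 ketone is disfavoured because the C11 hydrogen is endo, alkene formation toward C8 is excluded by Bredt's rule, and the remaining exit, loss of a methyl proton to the exo-methylene allylic alcohol, can return to the cation under the acidic conditions; the closest known reaction types are the acid-induced isomerisation of exo-2,3-epoxynorbornane to 3-nortricyclanol and the camphene–tricyclene 1,3-elimination of 2-methyl-2-norbornyl cations.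

Step 14
Reactants: 20 nortricyclanol lactone
Product: 21 C3,C11,C12-triol with C4–OTIPS
Conditions: LiAlH4, THF, 0 to 40 °C
Reagents that add atoms: none
Why: Hydride reduction of the lactone to the C3/C12 diol; the silyl ether and the cyclopropane are inert.

Step 15
Reactants: 21 C3,C11,C12-triol with C4–OTIPS
Product: 22 C3,C4,C11,C12-tetraol
Conditions: Bu4NF, THF, 60 °C
Reagents that add atoms: none
Why: Fluoride cleavage of the hindered silyl ether, run while no ester is present so that forcing conditions are harmless.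

Step 16
Reactants: 22 C3,C4,C11,C12-tetraol
Product: 25 C11,C12-diacetate with free C3/C4 diol, via phenylboronate 23 (not isolated), via diacetyl phenylboronate 24 (not isolated)
Conditions: PhB(OH)2, MgSO4, PhMe, 23 °C; then Ac2O, DMAP, pyridine, 40 °C; then propane-1,3-diol, CH2Cl2, 23 °C
Reagents that add atoms: acetic anhydride, CC(=O)OC(C)=O
Why: Transient boronic ester protection of the only cis-vicinal diol (C3 axial, C4 equatorial), DMAP-catalysed acetylation of the primary C12 and the hindered C11 hydroxyls, and boronate transesterification give the diacetate; masking C3–OH removes any need to distinguish it from the equally crowded C11–OH.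

Step 17
Reactants: 25 C11,C12-diacetate with free C3/C4 diol
Product: 26 CNP0111873.1 (C4,C11,C12-triacetate with free C3–OH)
Conditions: Ac2O (1.3 equiv), pyridine, DMAP (cat.), CH2Cl2, 0 °C
Reagents that add atoms: acetic anhydride, CC(=O)OC(C)=O
Why: Sterically controlled acylation of the equatorial C4–OH; the axial C3–OH is flanked by the syn-axial C12 methylene and C5 methyl and should stay free, and the acetate on the less hindered oxygen is also the thermodynamic position.

**Compound list**

1 | (R)-pantolactone | CC1(C)COC(=O)[C@@H]1O | starting material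
2 | (3R)-4,4-dimethyl-3-(triisopropylsilyloxy)oxolan-2-one | CC1(C)COC(=O)[C@@H]1O[Si](C(C)C)(C(C)C)C(C)C | intermediate
3 | (3R)-4,4-dimethyl-3-(triisopropylsilyloxy)oxolan-2-ol (anomers) | CC1(C)COC(O)[C@@H]1O[Si](C(C)C)(C(C)C)C(C)C | intermediate
4 | (3S)-2,2-dimethyl-3-(triisopropylsilyloxy)pent-4-en-1-ol | C=C[C@H](O[Si](C(C)C)(C(C)C)C(C)C)C(C)(C)CO | intermediate
5 | (3S)-2,2-dimethyl-3-(triisopropylsilyloxy)pent-4-enal | C=C[C@H](O[Si](C(C)C)(C(C)C)C(C)C)C(C)(C)C=O | intermediate
6 | 2-(2-bromoethyl)-2-methyl-1,3-dioxolane | CC1(CCBr)OCCO1 | starting material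
7 | (5S)-4,4-dimethyl-1-(2-methyl-1,3-dioxolan-2-yl)-5-(triisopropylsilyloxy)hept-6-en-3-ol (C3 epimers) | C=C[C@H](O[Si](C(C)C)(C(C)C)C(C)C)C(C)(C)C(O)CCC1(C)OCCO1 | intermediate
8 | (5S)-4,4-dimethyl-1-(2-methyl-1,3-dioxolan-2-yl)-5-(triisopropylsilyloxy)hept-6-en-3-one | C=C[C@H](O[Si](C(C)C)(C(C)C)C(C)C)C(C)(C)C(=O)CCC1(C)OCCO1 | intermediate
9 | (7S)-6,6-dimethyl-7-(triisopropylsilyloxy)non-8-ene-2,5-dione | C=C[C@H](O[Si](C(C)C)(C(C)C)C(C)C)C(C)(C)C(=O)CCC(C)=O | intermediate (not isolated)
10 | 3-[(3S)-2-methyl-3-(triisopropylsilyloxy)pent-4-en-2-yl]cyclopent-2-en-1-one | C=C[C@H](O[Si](C(C)C)(C(C)C)C(C)C)C(C)(C)C1=CC(=O)CC1 | intermediate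
11 | secondary ozonide (1,2,4-trioxolane) of the vinyl group of 10 | C1OOC(O1)[C@H](O[Si](C(C)C)(C(C)C)C(C)C)C(C)(C)C2=CC(=O)CC2 | intermediate (not isolated)
12 | (2R)-3-methyl-3-(3-oxocyclopent-1-en-1-yl)-2-(triisopropylsilyloxy)butanal | O=C[C@H](O[Si](C(C)C)(C(C)C)C(C)C)C(C)(C)C1=CC(=O)CC1 | intermediate
13 | methyl 2-(bromomethyl)acrylate | C=C(CBr)C(=O)OC | starting material
14 | methyl (4S,5R)-4-hydroxy-6-methyl-2-methylidene-6-(3-oxocyclopent-1-en-1-yl)-5-(triisopropylsilyloxy)heptanoate | C=C(C[C@H](O)[C@H](O[Si](C(C)C)(C(C)C)C(C)C)C(C)(C)C1=CC(=O)CC1)C(=O)OC | intermediate (not isolated)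
15 | (5S)-3-methylidene-5-[(1R)-2-methyl-2-(3-oxocyclopent-1-en-1-yl)-1-(triisopropylsilyloxy)propyl]oxolan-2-one | C=C1C[C@H](OC1=O)[C@H](O[Si](C(C)C)(C(C)C)C(C)C)C(C)(C)C1=CC(=O)CC1 | intermediate
16 | (5S)-5-[(1R)-2-(3-hydroxy-3-methylcyclopent-1-en-1-yl)-2-methyl-1-(triisopropylsilyloxy)propyl]-3-methylideneoxolan-2-one (carbinol epimers) | C=C1C[C@H](OC1=O)[C@H](O[Si](C(C)C)(C(C)C)C(C)C)C(C)(C)C1=CC(C)(O)CC1 | intermediate (not isolated)
17 | (5S)-3-methylidene-5-[(1R)-2-methyl-2-(3-methylcyclopenta-1,3-dien-1-yl)-1-(triisopropylsilyloxy)propyl]oxolan-2-one | C=C1C[C@H](OC1=O)[C@H](O[Si](C(C)C)(C(C)C)C(C)C)C(C)(C)C1=CC(C)=CC1 | intermediate (Diels–Alder precursor)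
18 | lactone-bridged tricyclic norbornene (Diels–Alder product) | O=C4[C@]12C[C@H](O4)[C@H](O[Si](C(C)C)(C(C)C)C(C)C)C(C)(C)[C@]13C[C@H](C2)C(C)=C3 | intermediate
19 | exo-10,11-epoxide of 18 | O=C4[C@]12C[C@H](O4)[C@H](O[Si](C(C)C)(C(C)C)C(C)C)C(C)(C)[C@]13C[C@H](C2)[C@@]5(C)O[C@@H]35 | intermediate
20 | nortricyclanol lactone | O=C4[C@]12C[C@H](O4)[C@H](O[Si](C(C)C)(C(C)C)C(C)C)C(C)(C)[C@]13C[C@@H]1[C@H]2[C@]1(C)[C@H]3O | intermediate
21 | C3,C11,C12-triol with C4–OTIPS | OC[C@]12C[C@H](O)[C@H](O[Si](C(C)C)(C(C)C)C(C)C)C(C)(C)[C@]13C[C@@H]1[C@H]2[C@]1(C)[C@H]3O | intermediate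
22 | C3,C4,C11,C12-tetraol | OC[C@]12C[C@H](O)[C@H](O)C(C)(C)[C@]13C[C@@H]1[C@H]2[C@]1(C)[C@H]3O | intermediate
23 | C3,C4-O-phenylboronate of 22 | OC[C@]12C[C@H]4[C@H](OB(c5ccccc5)O4)C(C)(C)[C@]13C[C@@H]1[C@H]2[C@]1(C)[C@H]3O | intermediate (not isolated)
24 | C11,C12-di-O-acetyl C3,C4-O-phenylboronate | CC(=O)OC[C@]12C[C@H]4[C@H](OB(c5ccccc5)O4)C(C)(C)[C@]13C[C@@H]1[C@H]2[C@]1(C)[C@H]3OC(C)=O | intermediate (not isolated)
25 | C11,C12-diacetate with free C3/C4 diol | CC(=O)OC[C@]12C[C@H](O)[C@H](O)C(C)(C)[C@]13C[C@@H]1[C@H]2[C@]1(C)[C@H]3OC(C)=O | intermediate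
26 | CNP0111873.1 | CC(=O)OC[C@]12C[C@H](O)[C@H](OC(C)=O)C(C)(C)[C@]13C[C@@H]1[C@H]2[C@]1(C)[C@H]3OC(C)=O | target

**Step count and risks**

Total step count: 17. Longest linear sequence: 17 steps from (R)-pantolactone.

Steps most likely to fail:

1. Step 13. After ionisation at C10 the cation may be deprotonated at the C10 methyl group instead of at C9, or be captured by a nucleophile, so that the C9–C10 bond does not form. The fallback uses known reactions and sets out from epoxide 19. The aluminium amide Et2Al(TMP) (from Et2AlCl and LiTMP, PhMe, 0 °C) should open the epoxide by syn β-elimination through the only available β-hydrogens, those of the methyl group, to give the exo-methylene allylic alcohol F1. This 2-methylenenorbornane is then isomerised under acid catalysis (TsOH·H2O, PhMe, 60 °C), the thermodynamically controlled camphene–tricyclene type of 1,3-elimination, which should funnel the material to nortricyclanol 20, where the route is rejoined.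

2. Step 11. Bond formation between the two fully substituted carbons C1 and C6 next to C5 may be slow, so that diene dimerisation or cycloaddition through the methyl-terminus tautomer competes. The fallback sets out from enone lactone 15 and also bypasses step 10. Soft enolisation (TBSOTf, Et3N, CH2Cl2, −78 to 0 °C) should give the cross-conjugated 2-silyloxycyclopentadiene F2, a far more reactive diene with no methyl on a terminus. Gentle warming (PhMe, 60 °C) should close the same two bonds to the silyl enol ether adduct F3. CsF and PhNTf2 (DME, 23 °C) should convert it into the enol triflate F4, and Suzuki–Miyaura methylation (Pd(PPh3)4, trimethylboroxine, K2CO3, dioxane, 90 °C) should return the route at adduct 18.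

3. Step 10. The organocerium reagent may attack the lactone carbonyl or add in a conjugate sense to the α-methylene lactone besides the enone carbonyl. The fallback sets out from 15. Takai–Lombardo methylenation (Zn, CH2Br2, TiCl4, THF/CH2Cl2, 0 to 23 °C), which is selective for ketones over esters, should give the exo-methylene triene F5. A trace of acid (TsOH·H2O, CH2Cl2, 0 °C) should isomerise it through the same allyl cation to cyclopentadiene 17, where the route is rejoined.

**Further compounds**

F1 | step 13 | exo-methylene allylic alcohol (C10=CH2, C11–OH exo, lactone, C4–OTIPS) | O=C4[C@]12C[C@H](O4)[C@H](O[Si](C(C)C)(C(C)C)C(C)C)C(C)(C)[C@]13C[C@H](C2)C(=C)[C@H]3O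
F2 | step 11 | 2-silyloxycyclopentadiene (C10–OTBS analogue of 17) | C=C1C[C@H](OC1=O)[C@H](O[Si](C(C)C)(C(C)C)C(C)C)C(C)(C)C1=CC(O[Si](C)(C)C(C)(C)C)=CC1
F3 | step 11 | silyl enol ether adduct (C10–OTBS analogue of 18) | O=C4[C@]12C[C@H](O4)[C@H](O[Si](C(C)C)(C(C)C)C(C)C)C(C)(C)[C@]13C[C@H](C2)C(O[Si](C)(C)C(C)(C)C)=C3
F4 | step 11 | enol triflate (C10–OTf analogue of 18) | O=C4[C@]12C[C@H](O4)[C@H](O[Si](C(C)C)(C(C)C)C(C)C)C(C)(C)[C@]13C[C@H](C2)C(OS(=O)(=O)C(F)(F)F)=C3
F5 | step 10 | exo-methylene triene (3-methylidenecyclopent-1-enyl analogue of 17) | C=C1C[C@H](OC1=O)[C@H](O[Si](C(C)C)(C(C)C)C(C)C)C(C)(C)C1=CC(=C)CC1
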